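**Plan**

1. Numbering (labdane): ring A = C1–C5 + C10, ring B = C5–C10, side chain C11–C16 on C9, C17 on C8, C18/C19 on C4, C20 on C10. The target is (13S)-3β-hydroxylabd-7-en-15-yl acetate (normal series: 5α-H, 9α-H, 10β-methyl).
2. Cuts, in retrosynthetic order: acetyl–O15; C8–C17 (methyl onto a C7=C8 enol triflate of an 8-ketone); the C3–H, C5–H and C1/C2–H bonds (reductions); ring A at C4–C5 and C1–C10 in one event; C9–C11 (conjugate addition with silyl trapping).
3. Enabling feature: in ring A the oxygenated C3 lies between the gem-dimethyl carbon C4 and the C2–C1 ethylene, and C4 and C1 both end on the ring-fusion bond C5–C10. C1–C2–C3(=O)–C4Me2 is therefore the skeleton of 3-ethoxy-2,2-dimethylcyclobutanone. Its strained ring bond between CMe2 and CH(OEt) (future C4 and C1) opens to an enolate/oxocarbenium pair that takes up C5=C10 of a ring B silyl enol ether, so ring A arises from the four-membered ring by a two-atom ring expansion.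
4. Forward order: ring B is bought as an achiral ketal enone and methylated; the side chain is joined at C9; ring A is grown onto C5/C10 from the cyclobutanone; the two auxiliary oxygens (C1–OEt, C5–OH) leave as a diene that is hydrogenated; C3 is reduced; the C8 ketal becomes the C7=C8–C17 unit; deprotection and O15 acetylation finish.
5. Stereochemistry: C13 from monomethyl (R)-3-methylglutarate; C9 from the chiral copper catalyst; C10 from C9 (electrophile anti to the side chain); C5 from hydrogenation anti to C20; C3 from axial hydride attack.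

Key step: step 9

Assumption: the enone ketal, the (R)-hemiester, isobutyryl chloride and ethyl vinyl ether are catalogue compounds; the cyclobutanone is used as the racemate and the C1/C5 epimers formed in the ring expansion are carried together because both centres are erased in the following step; the sense of induction of the copper catalyst is fixed in a trial run and the ligand enantiomer chosen accordingly.

**Route**

Step 1
Reactants: 1 1,4-dioxaspiro[4.5]dec-6-en-8-one
Product: 2 7-iodo-1,4-dioxaspiro[4.5]dec-6-en-8-one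
Conditions: I2, pyridine, CH2Cl2, 0 °C to rt
Reagents that add atoms: iodine, II
Why: α-Iodination of a cyclic enone by a Morita–Baylis–Hillman-type addition–iodination–elimination should place iodine only on the α-carbon, the future C10.

Step 2
Reactants: 2 7-iodo-1,4-dioxaspiro[4.5]dec-6-en-8-one
Product: 3 7-methyl-1,4-dioxaspiro[4.5]dec-6-en-8-one
Conditions: MeB(OH)2, PdCl2(dppf) (5 mol%), K3PO4, THF–H2O, 65 °C
Reagents that add atoms: methylboronic acid, CB(O)O
Why: Suzuki–Miyaura coupling of the activated α-iodoenone should install the future C20 methyl regiospecifically and leave the ketal untouched.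

Step 3
Reactants: 4 (R)-5-methoxy-3-methyl-5-oxopentanoic acid (monomethyl (R)-3-methylglutarate)
Product: 5 methyl (R)-5-hydroxy-3-methylpentanoate
Conditions: BH3·SMe2, THF, −10 °C to rt; MeOH quench
Reagents that add atoms: none
Why: Borane reduces the free acid through its acyloxyborane much faster than the methyl ester, so the two arms of the glutarate are differentiated while the stereocentre (future C13) is untouched.

Step 4
Reactants: 5 methyl (R)-5-hydroxy-3-methylpentanoate
Product: 6 methyl (R)-3-methyl-5-(triisopropylsilyloxy)pentanoate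
Conditions: iPr3SiCl, imidazole, DMF, rt
Reagents that add atoms: chlorotriisopropylsilane, CC(C)[Si](Cl)(C(C)C)C(C)C
Why: Standard silylation of a primary alcohol; the triisopropylsilyl ether should survive Grignard formation, the Lewis acid, hydrogenation and hydride, and leave with fluoride at the end.

Step 5
Reactants: 6 methyl (R)-3-methyl-5-(triisopropylsilyloxy)pentanoate
Product: 7 (S)-3-methyl-5-(triisopropylsilyloxy)pentan-1-ol
Conditions: LiAlH4, THF, 0 °C
Reagents that add atoms: none
Why: Hydride reduction of the ester gives the primary alcohol whose carbon becomes C11.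

Step 6
Reactants: 7 (S)-3-methyl-5-(triisopropylsilyloxy)pentan-1-ol
Product: 8 (R)-(5-bromo-3-methylpentyloxy)triisopropylsilane
Conditions: CBr4, PPh3, CH2Cl2, 0 °C
Reagents that add atoms: carbon tetrabromide, BrC(Br)(Br)Br
Why: Appel reaction converts the primary alcohol into the bromide under neutral conditions that do not affect the silyl ether.

Step 7
Reactants: 9 isobutyryl chloride; 10 ethyl vinyl ether
Product: 12 3-ethoxy-2,2-dimethylcyclobutanone (racemic), via dimethylketene 11 (not isolated)
Conditions: Et3N, excess 10, MeCN, reflux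
Reagents that add atoms: none
Why: Dehydrochlorination gives dimethylketene, whose thermal [2+2] cycloaddition with the enol ether joins the nucleophilic CH2 terminus to the ketene carbonyl carbon and so gives the 3-ethoxy regioisomer.

Step 8
Reactants: 8 (R)-(5-bromo-3-methylpentyloxy)triisopropylsilane; 3 7-methyl-1,4-dioxaspiro[4.5]dec-6-en-8-one
Product: 15 (6R)-7-methyl-6-[(3S)-3-methyl-5-(triisopropylsilyloxy)pentyl]-8-(trimethylsilyloxy)-1,4-dioxaspiro[4.5]dec-7-ene, via Grignard reagent 13 (not isolated), via bromomagnesium enolate 14 (not isolated)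
Conditions: Mg, THF, 40 °C; Cu(OTf)2 (5 mol%), chiral imidazolinium carbene precursor (6 mol%), 3, Et2O, −30 °C; Me3SiCl, Et3N, DMPU, −30 °C to rt
Reagents that add atoms: chlorotrimethylsilane, C[Si](C)(C)Cl
Why: Copper-catalysed asymmetric conjugate addition of a Grignard reagent to an α-substituted cyclic enone with silyl trapping of the enolate should set C9 under control of the chiral copper–carbene complex and deliver the tetrasubstituted C5=C10 enol ether regiospecifically.

Step 9
Reactants: 15 (6R)-7-methyl-6-[(3S)-3-methyl-5-(triisopropylsilyloxy)pentyl]-8-(trimethylsilyloxy)-1,4-dioxaspiro[4.5]dec-7-ene; 12 3-ethoxy-2,2-dimethylcyclobutanone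
Product: 17 1ξ-ethoxy-8,8-ethylenedioxy-5ξ-hydroxy-15-(triisopropylsilyloxy)-17-norlabdan-3-one (C1/C5 epimers), via trimethylsilyl ether adduct 16 (not isolated)
Conditions: EtAlCl2 (1.5 equiv), CH2Cl2, −78 to −45 °C; aq. NaHCO3; then AcOH–THF–H2O, rt
Reagents that add atoms: none
Why: EtAlCl2 binds the carbonyl of 12 and the strained ring bond between CMe2 and CH(OEt) ionises to an aluminium enolate (future C4) and an ethyl oxocarbenium ion (future C1); C10 of silyl enol ether 15 attacks C1 and the resulting silyloxocarbenium ion at C5 is captured by the enolate at C4, so that C5 and C10 are inserted into the four-membered ring. The closest known reaction type is the Lewis-acid-mediated formal [4+2] cycloaddition of 3-alkoxycyclobutanones with silyl enol ethers, a strain-release counterpart of a Mukaiyama–Michael/aldol (Robinson-type) sequence. Ring A is closed at C4–C5 in the 6-(enolendo)-exo-trig mode, as a two-atom ring expansion of the cyclobutanone. C10 is controlled by the resident C9 centre, because the electrophile adds to the face of the enol ether opposite the pseudo-axial side chain, which places C1 trans and C20 cis to the side chain; C1 and C5 form as epimer mixtures that do not matter since both oxygens are eliminated in step 10. The step needs cleavage of the more substituted ring bond of 12, secured by the gem-dimethyl group and the ethoxy donor, and the C10-to-C1/C4-to-C5 sense of union, secured by the fixed polarity of both partners. The mild acidic work-up should remove the tertiary trimethylsilyl group without touching the dioxolane or the triisopropylsilyl ether.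

Step 10
Reactants: 17 1ξ-ethoxy-8,8-ethylenedioxy-5ξ-hydroxy-15-(triisopropylsilyloxy)-17-norlabdan-3-one
Product: 19 8,8-ethylenedioxy-15-(triisopropylsilyloxy)-17-norlabda-1,5-dien-3-one, via 5-ene ethoxy ketone 18 (not isolated)
Conditions: SOCl2, pyridine, CH2Cl2, −20 to 0 °C; then DBU, PhMe, 60 °C
Reagents that add atoms: none
Why: Dehydration of the tertiary alcohol through its chlorosulfite can only go towards C6 because C4 and C10 are quaternary, and DBU then effects E1cB loss of ethanol from the β-ethoxy ketone, so both uncontrolled centres of step 9 are erased.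

Step 11
Reactants: 19 8,8-ethylenedioxy-15-(triisopropylsilyloxy)-17-norlabda-1,5-dien-3-one
Product: 20 8,8-ethylenedioxy-15-(triisopropylsilyloxy)-17-nor-5α-labdan-3-one
Conditions: H2 (40 bar), Pd/C, EtOAc, rt
Reagents that add atoms: none
Why: Heterogeneous catalytic hydrogenation should saturate the enone double bond readily and add hydrogen to C5=C6 from the α face, opposite the axial C20 and 4β methyl groups, which sets the trans ring fusion.

Step 12
Reactants: 20 8,8-ethylenedioxy-15-(triisopropylsilyloxy)-17-nor-5α-labdan-3-one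
Product: 22 3β-hydroxy-15-(triisopropylsilyloxy)-17-nor-5α-labdan-8-one, via ketal alcohol 21 (not isolated)
Conditions: NaBH4, MeOH–THF, 0 °C; then 1 M HCl, THF, rt
Reagents that add atoms: water, O
Why: Borohydride attacks the 4,4-dimethyl 3-ketone axially from the α face, away from the 4β methyl, to give the equatorial 3β alcohol, and acid-catalysed ketal hydrolysis then frees the C8 ketone with C9 kept in its more stable equatorial configuration.

Step 13
Reactants: 22 3β-hydroxy-15-(triisopropylsilyloxy)-17-nor-5α-labdan-8-one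
Product: 23 3β-(triethylsilyloxy)-15-(triisopropylsilyloxy)-17-nor-5α-labdan-8-one
Conditions: Et3SiOTf, 2,6-lutidine, CH2Cl2, −78 °C
Reagents that add atoms: triethylsilyl trifluoromethanesulfonate, CC[Si](CC)(CC)OS(=O)(=O)C(F)(F)F
Why: Silylation of the hindered secondary alcohol makes it inert to the strong base and the triflating agent of the next step.

Step 14
Reactants: 23 3β-(triethylsilyloxy)-15-(triisopropylsilyloxy)-17-nor-5α-labdan-8-one
Product: 25 3β-(triethylsilyloxy)-15-(triisopropylsilyloxy)-17-norlabd-7-en-8-yl trifluoromethanesulfonate, via potassium enolate 24 (not isolated)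
Conditions: KN(SiMe3)2, THF, −78 °C; then PhNTf2, −78 to 0 °C
Reagents that add atoms: N-phenylbis(trifluoromethanesulfonimide), O=S(=O)(N(c1ccccc1)S(=O)(=O)C(F)(F)F)C(F)(F)F
Why: Kinetic deprotonation should occur at the unhindered C7 methylene and not at the tertiary C9 next to quaternary C10, and O-sulfonylation of the enolate fixes the double bond at C7=C8.

Step 15
Reactants: 25 3β-(triethylsilyloxy)-15-(triisopropylsilyloxy)-17-norlabd-7-en-8-yl trifluoromethanesulfonate
Product: 26 3β-(triethylsilyloxy)-15-(triisopropylsilyloxy)labd-7-ene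
Conditions: MeMgBr, Fe(acac)3 (5 mol%), THF–NMP, −30 to 0 °C
Reagents that add atoms: methylmagnesium bromide, C[Mg]Br
Why: Iron-catalysed Kumada-type cross-coupling of the alkenyl triflate replaces the triflate by the C17 methyl without moving the double bond.

Step 16
Reactants: 26 3β-(triethylsilyloxy)-15-(triisopropylsilyloxy)labd-7-ene
Product: 27 (13S)-labd-7-ene-3β,15-diol
Conditions: Bu4NF, THF, rt to 45 °C
Reagents that add atoms: none
Why: Fluoride-mediated desilylation cleaves both silyl ethers in one operation.

Step 17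
Reactants: 27 (13S)-labd-7-ene-3β,15-diol
Product: 28 (13S)-3β-hydroxylabd-7-en-15-yl acetate
Conditions: AcCl (1.05 equiv), 2,4,6-collidine, CH2Cl2, −78 °C
Reagents that add atoms: acetyl chloride, CC(=O)Cl
Why: Chemoselective acylation should take the unhindered primary C15 alcohol and leave the neopentyl-type secondary 3β alcohol free.

**Compound list**

1 | 1,4-dioxaspiro[4.5]dec-6-en-8-one | O=C1CCC2(OCCO2)C=C1 | starting material
2 | 7-iodo-1,4-dioxaspiro[4.5]dec-6-en-8-one | O=C1CCC2(OCCO2)C=C1I | intermediate
3 | 7-methyl-1,4-dioxaspiro[4.5]dec-6-en-8-one | O=C1CCC2(OCCO2)C=C1C | intermediate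
4 | (R)-5-methoxy-3-methyl-5-oxopentanoic acid (monomethyl (R)-3-methylglutarate) | OC(=O)C[C@@H](C)CC(=O)OC | starting material
5 | methyl (R)-5-hydroxy-3-methylpentanoate | OCC[C@@H](C)CC(=O)OC | intermediate
6 | methyl (R)-3-methyl-5-(triisopropylsilyloxy)pentanoate | CC(C)[Si](C(C)C)(C(C)C)OCC[C@@H](C)CC(=O)OC | intermediate
7 | (S)-3-methyl-5-(triisopropylsilyloxy)pentan-1-ol | CC(C)[Si](C(C)C)(C(C)C)OCC[C@@H](C)CCO | intermediate
8 | (R)-(5-bromo-3-methylpentyloxy)triisopropylsilane | CC(C)[Si](C(C)C)(C(C)C)OCC[C@@H](C)CCBr | intermediate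
9 | isobutyryl chloride | CC(C)C(=O)Cl | starting material
10 | ethyl vinyl ether | C=COCC | starting material
11 | dimethylketene (formed in the flask) | CC(C)=C=O | intermediate
12 | 3-ethoxy-2,2-dimethylcyclobutanone (racemic) | CCOC1CC(=O)C1(C)C | intermediate
13 | [(R)-3-methyl-5-(triisopropylsilyloxy)pentyl]magnesium bromide (formed in the flask) | CC(C)[Si](C(C)C)(C(C)C)OCC[C@@H](C)CC[Mg]Br | intermediate
14 | bromomagnesium enolate of the conjugate adduct (C5–O–MgBr, C5=C10; formed in the flask) | CC(C)[Si](C(C)C)(C(C)C)OCC[C@@H](C)CC[C@H]1C2(OCCO2)CCC(O[Mg]Br)=C1C | intermediate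
15 | (6R)-7-methyl-6-[(3S)-3-methyl-5-(triisopropylsilyloxy)pentyl]-8-(trimethylsilyloxy)-1,4-dioxaspiro[4.5]dec-7-ene | CC(C)[Si](C(C)C)(C(C)C)OCC[C@@H](C)CC[C@H]1C2(OCCO2)CCC(O[Si](C)(C)C)=C1C | intermediate
16 | 1ξ-ethoxy-8,8-ethylenedioxy-5ξ-(trimethylsilyloxy)-15-(triisopropylsilyloxy)-17-norlabdan-3-one (9β side chain, 10β-methyl, 13S; C1/C5 epimers; formed in the flask) | CC(C)[Si](C(C)C)(C(C)C)OCC[C@@H](C)CC[C@H]1C3(OCCO3)CCC2(O[Si](C)(C)C)C(C)(C)C(=O)CC(OCC)[C@]12C | intermediate
17 | 1ξ-ethoxy-8,8-ethylenedioxy-5ξ-hydroxy-15-(triisopropylsilyloxy)-17-norlabdan-3-one (C1/C5 epimers) | CC(C)[Si](C(C)C)(C(C)C)OCC[C@@H](C)CC[C@H]1C3(OCCO3)CCC2(O)C(C)(C)C(=O)CC(OCC)[C@]12C | intermediate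
18 | 1ξ-ethoxy-8,8-ethylenedioxy-15-(triisopropylsilyloxy)-17-norlabd-5-en-3-one (formed in the flask) | CC(C)[Si](C(C)C)(C(C)C)OCC[C@@H](C)CC[C@H]1C3(OCCO3)CC=C2C(C)(C)C(=O)CC(OCC)[C@]12C | intermediate
19 | 8,8-ethylenedioxy-15-(triisopropylsilyloxy)-17-norlabda-1,5-dien-3-one | CC(C)[Si](C(C)C)(C(C)C)OCC[C@@H](C)CC[C@H]1C3(OCCO3)CC=C2C(C)(C)C(=O)C=C[C@]12C | intermediate
20 | 8,8-ethylenedioxy-15-(triisopropylsilyloxy)-17-nor-5α-labdan-3-one (trans-fused) | CC(C)[Si](C(C)C)(C(C)C)OCC[C@@H](C)CC[C@H]1C3(OCCO3)CC[C@H]2C(C)(C)C(=O)CC[C@]12C | intermediate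
21 | 8,8-ethylenedioxy-15-(triisopropylsilyloxy)-17-nor-5α-labdan-3β-ol (formed in the flask) | CC(C)[Si](C(C)C)(C(C)C)OCC[C@@H](C)CC[C@H]1C3(OCCO3)CC[C@H]2C(C)(C)[C@@H](O)CC[C@]12C | intermediate
22 | 3β-hydroxy-15-(triisopropylsilyloxy)-17-nor-5α-labdan-8-one | CC(C)[Si](C(C)C)(C(C)C)OCC[C@@H](C)CC[C@H]1C(=O)CC[C@H]2C(C)(C)[C@@H](O)CC[C@]12C | intermediate
23 | 3β-(triethylsilyloxy)-15-(triisopropylsilyloxy)-17-nor-5α-labdan-8-one | CC(C)[Si](C(C)C)(C(C)C)OCC[C@@H](C)CC[C@H]1C(=O)CC[C@H]2C(C)(C)[C@@H](O[Si](CC)(CC)CC)CC[C@]12C | intermediate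
24 | potassium C7=C8 enolate of 23 (formed in the flask) | CC(C)[Si](C(C)C)(C(C)C)OCC[C@@H](C)CC[C@H]1C(O[K])=CC[C@H]2C(C)(C)[C@@H](O[Si](CC)(CC)CC)CC[C@]12C | intermediate
25 | 3β-(triethylsilyloxy)-15-(triisopropylsilyloxy)-17-norlabd-7-en-8-yl trifluoromethanesulfonate | CC(C)[Si](C(C)C)(C(C)C)OCC[C@@H](C)CC[C@H]1C(OS(=O)(=O)C(F)(F)F)=CC[C@H]2C(C)(C)[C@@H](O[Si](CC)(CC)CC)CC[C@]12C | intermediate
26 | 3β-(triethylsilyloxy)-15-(triisopropylsilyloxy)labd-7-ene | CC(C)[Si](C(C)C)(C(C)C)OCC[C@@H](C)CC[C@H]1C(C)=CC[C@H]2C(C)(C)[C@@H](O[Si](CC)(CC)CC)CC[C@]12C | intermediate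
27 | (13S)-labd-7-ene-3β,15-diol | OCC[C@@H](C)CC[C@H]1C(C)=CC[C@H]2C(C)(C)[C@@H](O)CC[C@]12C | intermediate
28 | (13S)-3β-hydroxylabd-7-en-15-yl acetate | CC(=O)OCC[C@@H](C)CC[C@H]1C(C)=CC[C@H]2C(C)(C)[C@@H](O)CC[C@]12C | target

**Summary and risks**

Total step count: 17. Longest linear sequence: 14 steps (from 4 through steps 3–6 and 8–17 to 28).

Steps most likely to fail:

Step 9. The second bond may not form: the aldol closure has to join the fully substituted C4 enolate carbon to C5 beside the quaternary C10, so the cascade could stop after the C1–C10 bond, and the aluminium Lewis acid could ionise the dioxolane. Fallback, setting out from 15 and coming back at 20: a Mukaiyama–Michael addition of 15 to pent-1-en-3-one (BF3·OEt2, iPrOH, CH2Cl2, −78 °C) should give the 1,5-diketone F1 with the same anti sense at C10. Aldol condensation (KOH, MeOH) then closes ring A as the 4-methyl-4-en-3-one F2. Birch-type reductive methylation (Li, NH3, tBuOH, then MeI) should deliver the 4,4-dimethyl trans-fused ketone 20 directly, so steps 10 and 11 are not needed on this path.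

Step 8. Competing 1,2-addition and weak enantioface discrimination are possible, because the enone carries substituents at both the α- and the γ-carbon. Fallback, setting out from 8 and 1 and coming back at 15: the Grignard reagent 13 made from 8 is added under CuBr·SMe2/chiral diphosphine catalysis to the unmethylated enone 1, a substrate class on which such additions are well established. The resulting bromomagnesium enolate F3 is methylated in the flask (MeI, DMPU) to the trans-2-methyl-3-alkyl ketone F4. Thermodynamic silylation (Me3SiCl, NaI, Et3N, MeCN) towards the more substituted enol ether then gives 15.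

Step 11. The hindered C5=C6 bond may be saturated incompletely, or hydrogen may be delivered to the β face and give the cis ring fusion. Fallback, setting out from 19 and coming back at 20: only the enone double bond is hydrogenated (H2, 1 bar, Pd/C, EtOAc) to the 5-en-3-one F5. The C5=C6 bond is then reduced by stepwise hydrogen-atom transfer (Mn(dpm)3, PhSiH3, tBuOOH, iPrOH), in which the tertiary C5 radical is quenched under thermodynamic control to the trans-fused 20.

Further compounds
F1 | step 9 | (6R,7R)-ketal diketone: 7-methyl-6-[(3S)-3-methyl-5-(triisopropylsilyloxy)pentyl]-7-(3-oxopentyl)-1,4-dioxaspiro[4.5]decan-8-one (3-oxopentyl trans to the side chain) | CC(C)[Si](C(C)C)(C(C)C)OCC[C@@H](C)CC[C@H]1C2(OCCO2)CCC(=O)[C@]1(C)CCC(=O)CC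
F2 | step 9 | 8,8-ethylenedioxy-15-(triisopropylsilyloxy)-17,19-dinorlabd-4-en-3-one (4-methyl-4-en-3-one) | CC(C)[Si](C(C)C)(C(C)C)OCC[C@@H](C)CC[C@H]1C3(OCCO3)CCC2=C(C)C(=O)CC[C@]12C
F3 | step 8 | bromomagnesium enolate from conjugate addition of 13 to 1 (no C10 methyl) | CC(C)[Si](C(C)C)(C(C)C)OCC[C@@H](C)CC[C@H]1C2(OCCO2)CCC(O[Mg]Br)=C1
F4 | step 8 | trans-7-methyl-6-[(3S)-3-methyl-5-(triisopropylsilyloxy)pentyl]-1,4-dioxaspiro[4.5]decan-8-one | CC(C)[Si](C(C)C)(C(C)C)OCC[C@@H](C)CC[C@H]1C2(OCCO2)CCC(=O)[C@@H]1C
F5 | step 11 | 8,8-ethylenedioxy-15-(triisopropylsilyloxy)-17-norlabd-5-en-3-one | CC(C)[Si](C(C)C)(C(C)C)OCC[C@@H](C)CC[C@H]1C3(OCCO3)CC=C2C(C)(C)C(=O)CC[C@]12C
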